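**Retrosynthetic overview**

1. Target 45 ⇐ acetates and the free C9–OH are unveiled last; C6–Cl comes from SN2 inversion of a C6 carbinol; the ten-membered ring is closed (C5–C6) by intramolecular alkenyl triflate/aldehyde coupling.
2. The γ-lactone (C7–O) comes from iodolactonisation of a C7 vinyl / C19 acid; the C8–C9 bond is made by intermolecular aldol addition of the L-malate-derived dioxolanone 31 (C7, C8, C17–C19) to ring-A aldehyde 27.
3. Aldehyde 27 comes from a Hajos–Parrish-type hydrindane whose cyclopentene (C3=C9) is cleaved by ozonolysis, giving the C9 carbonyl and the C2–C5 arm.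
4. Ring-A stereocentres: amino-acid-mediated annulation (C1), alkaline epoxidation (13α,14α), hydride anti to the oxirane (12α-OH), hydroxyl-directed cis-hydrogenation (C10, C11).
5. Ring order: six-membered carbocycle (with a sacrificial cyclopentane) → oxirane → γ-lactone → ten-membered ring.

Convention (one line): locants are those of the target skeleton (C1 quaternary C–CH3 [C15]; C2 CH–OAc; C3, C4 CH2; C5 C=CH2 [C16]; C6 CHCl; C7 lactone CH–O; C8 C–OH; C9 CH–OH; C10 ring CH; C11 CH–CH3 [C20]; C12 CH–OAc; C13/C14 oxirane; C17 CH–CH3 [C18]; C19 lactone C=O); β = face of the six-membered ring carrying the C1 methyl, α = the other face; PMB = 4-methoxybenzyl, TBS = tert-butyldimethylsilyl, TES = triethylsilyl, Tf = trifluoromethanesulfonyl. The route is a plan reasoned from known reaction types; no step has been run.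

**Route**

Step 1
Reactants: 1 2-methylcyclopentane-1,3-dione; 2 pent-1-en-3-one (ethyl vinyl ketone)
Product: 3 2-methyl-2-(3-oxopentyl)cyclopentane-1,3-dione
Conditions: AcOH (cat.), H2O, 75 °C
Reagents that add atoms: none
Why: Michael addition of the acidic cyclic 1,3-dione to the enone; no stereocentre is formed.

Step 2
Reactants: 3 triketone
Product: 4 (S)-4,7a-dimethyl-2,3,7,7a-tetrahydro-1H-indene-1,5(6H)-dione
Conditions: L-phenylalanine (1 equiv), (1S)-camphor-10-sulfonic acid (0.5 equiv), MeCN, reflux; recrystallise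
Reagents that add atoms: none
Why: Hajos–Parrish–Eder–Sauer–Wiechert aldol condensation; the L-amino-acid enamine differentiates the two enantiotopic ring carbonyls and sets the quaternary C1 as S.

Step 3
Reactants: 4 (S)-enedione
Product: 5 (1S,7aS)-1-hydroxy-4,7a-dimethyl-1,2,3,6,7,7a-hexahydro-5H-inden-5-one (2β-alcohol)
Conditions: NaBH4 (0.3 equiv), EtOH, −20 °C
Reagents that add atoms: none
Why: Chemoselective hydride reduction of the saturated cyclopentanone over the enone; hydride attacks anti to the angular methyl, giving the 2β-alcohol (temporary protection of C2).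

Step 4
Reactants: 5 2β-hydroxy enone
Product: 6 2β-TBS ether of 5
Conditions: TBSCl, imidazole, DMF, 25 °C
Reagents that add atoms: tert-butyldimethylsilyl chloride, CC(C)(C)[Si](C)(C)Cl
Why: Standard silylation of a secondary alcohol; no stereocentre is touched.

Step 5
Reactants: 6 TBS ether enone
Product: 8 cross-conjugated dienone (C12 ketone; C10=C11 and C13=C14; 2β-OTBS), via trimethylsilyl dienol ether 7 (not isolated)
Conditions: LiN(iPr)2, Me3SiCl, THF, −78 °C; then Pd(OAc)2 (1.1 equiv), MeCN, 25 °C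
Reagents that add atoms: none
Why: Saegusa–Ito oxidation: kinetic deprotonation at C13 gives the silyl dienol ether, and palladation/β-hydride elimination installs C13=C14.

Step 6
Reactants: 8 cross-conjugated dienone
Product: 9 13α,14α-epoxy enone (C12 ketone, C10=C11, 2β-OTBS)
Conditions: 30% H2O2, NaOH (aq), MeOH, 0 °C
Reagents that add atoms: hydrogen peroxide, OO
Why: Weitz–Scheffer nucleophilic epoxidation; hydroperoxide adds only to the disubstituted enone arm (C14) and from the α-face, anti to the angular C1 methyl.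

Step 7
Reactants: 9 epoxy enone
Product: 10 13α,14α-epoxy-12α-allylic alcohol (C10=C11, 2β-OTBS)
Conditions: NaBH4, CeCl3·7H2O, MeOH, −78 °C
Reagents that add atoms: none
Why: Luche 1,2-reduction; hydride is delivered anti to the oxirane oxygen (β-face), giving the cis-epoxy alcohol with 12α-OH.

Step 8
Reactants: 10 epoxy allylic alcohol
Product: 11 trans-hydrindane epoxy alcohol (10α-H, 11β-CH3, 12α-OH, 13α,14α-oxirane, 2β-OTBS)
Conditions: H2 (1 atm), [Ir(cod)(PCy3)(py)]PF6 (10 mol %), CH2Cl2, 25 °C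
Reagents that add atoms: none
Why: Hydroxyl-directed homogeneous hydrogenation: iridium bound to the 12α-OH adds H2 cis to the α-face of the tetrasubstituted alkene, setting 10α-H (trans fusion) and 11α-H (11β-methyl); the β-face is also shielded by the angular methyl.

Step 9
Reactants: 11 epoxy alcohol
Product: 12 12α-PMB ether of 11
Conditions: NaH, 4-MeOC6H4CH2Cl, Bu4NI (cat.), THF/DMF, 0 → 25 °C
Reagents that add atoms: 4-methoxybenzyl chloride, COc1ccc(CCl)cc1
Why: Williamson etherification; the alkoxide is cis to the oxirane, so Payne rearrangement is geometrically impossible.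

Step 10
Reactants: 12 PMB ether
Product: 13 2β-alcohol (12α-OPMB, oxirane)
Conditions: Bu4NF, THF, 25 °C
Reagents that add atoms: none
Why: Fluoride-mediated desilylation; ether and oxirane are inert.

Step 11
Reactants: 13 2β-alcohol
Product: 14 C2 ketone (trans-hydrindanone)
Conditions: Dess–Martin periodinane, NaHCO3, CH2Cl2, 25 °C
Reagents that add atoms: none
Why: Dess–Martin oxidation of the secondary alcohol under buffered, non-epimerising conditions.

Step 12
Reactants: 14 C2 ketone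
Product: 16 cyclopentenone (C2 ketone, C3=C9), via C2 trimethylsilyl enol ether 15 (not isolated)
Conditions: LiN(iPr)2, Me3SiCl, THF, −78 °C; then Pd(OAc)2 (1.1 equiv), MeCN, 25 °C
Reagents that add atoms: none
Why: Saegusa–Ito oxidation; the ketone can enolise only toward C3 because C1 is quaternary.

Step 13
Reactants: 16 cyclopentenone
Product: 17 2β-allylic alcohol (C3=C9)
Conditions: NaBH4, CeCl3·7H2O, MeOH, −78 °C
Reagents that add atoms: none
Why: Luche 1,2-reduction; hydride again attacks from the α-face opposite the angular methyl, giving the 2β-alcohol (the wrong C2 epimer, corrected in step 14).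

Step 14
Reactants: 17 2β-allylic alcohol
Product: 18 2α-(4-nitrobenzoate) (2R)
Conditions: 4-O2NC6H4CO2H, PPh3, iPrO2CN=NCO2iPr, THF, 0 → 25 °C
Reagents that add atoms: 4-nitrobenzoic acid, OC(=O)c1ccc(cc1)[N+](=O)[O-]
Why: Mitsunobu reaction; SN2 attack of the carboxylate from the open α-face inverts C2 to the required 2R (2α-oxygen, trans to the C1 methyl).

Step 15
Reactants: 18 2α-(4-nitrobenzoate)
Product: 19 2α-allylic alcohol
Conditions: K2CO3 (cat.), MeOH, 0 °C
Reagents that add atoms: none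
Why: Transesterification (acyl–oxygen cleavage), so the C2 configuration is retained.

Step 16
Reactants: 19 2α-allylic alcohol
Product: 20 2α,12α-bis-PMB ether cyclopentene
Conditions: NaH, 4-MeOC6H4CH2Cl, Bu4NI (cat.), DMF, 0 → 25 °C
Reagents that add atoms: 4-methoxybenzyl chloride, COc1ccc(CCl)cc1
Why: Williamson etherification; no stereocentre is touched.

Step 17
Reactants: 20 bis-PMB cyclopentene
Product: 22 C3 aldehyde C9 methyl ester (ring-opened), via methoxy hydroperoxide aldehyde 21 (not isolated)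
Conditions: O3, NaHCO3, CH2Cl2/MeOH 5:1, −78 °C (to first blue tint); then Ac2O, Et3N, 0 → 25 °C
Reagents that add atoms: ozone, [O-][O+]=O; methanol, CO
Why: Criegee ozonolysis with Schreiber's dehydrative work-up; the carbonyl oxide forms at C9, remote from the electron-withdrawing C2 ether, is trapped by methanol and dehydrated to the methyl ester, while C3 stays an aldehyde.

Step 18
Reactants: 22 aldehyde ester
Product: 23 (E)-enone (C3=C4, C5 methyl ketone)
Conditions: Ph3P=CHC(O)CH3, toluene, 60 °C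
Reagents that add atoms: 1-(triphenyl-λ5-phosphanylidene)propan-2-one, CC(=O)C=P(c1ccccc1)(c1ccccc1)c1ccccc1
Why: Wittig olefination with a stabilised ylide is aldehyde-selective and E-selective under neutral conditions; it brings in C4, C5 and C16.

Step 19
Reactants: 23 (E)-enone
Product: 24 C5 methyl ketone (saturated C3–C4)
Conditions: H2 (1 atm), RhCl(PPh3)3 (5 mol %), benzene, 25 °C
Reagents that add atoms: none
Why: Homogeneous hydrogenation of the disubstituted conjugated alkene; benzyl-type ethers, oxirane and carbonyls are untouched.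

Step 20
Reactants: 24 methyl ketone
Product: 25 C5 alkenyl triflate (C5=C16) C9 methyl ester
Conditions: LiN(iPr)2, THF, −78 °C; then PhNTf2, −78 → 0 °C
Reagents that add atoms: N-phenylbis(trifluoromethanesulfonimide), O=S(=O)(N(c1ccccc1)S(=O)(=O)C(F)(F)F)C(F)(F)F
Why: Kinetic deprotonation at the methyl group and O-triflation of the less substituted enolate give the 2-triflyloxy-1-alkene (enol triflate formation).

Step 21
Reactants: 25 triflate ester
Product: 26 C9 primary alcohol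
Conditions: iBu2AlH (2.5 equiv), CH2Cl2, −78 → −20 °C; aqueous KNaC4H4O6 work-up
Reagents that add atoms: none
Why: Hydride reduction of the ester to the alcohol; triflate, oxirane and ethers are inert at low temperature.

Step 22
Reactants: 26 primary alcohol
Product: 27 C9 aldehyde (fragment 1)
Conditions: Dess–Martin periodinane, NaHCO3, CH2Cl2, 0 → 25 °C
Reagents that add atoms: none
Why: Dess–Martin oxidation is non-basic, so the α-stereocentre C10 is not epimerised.

Step 23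
Reactants: 28 diethyl (S)-malate
Product: 29 diethyl (2S,3R)-2-hydroxy-3-methylsuccinate
Conditions: LiN(iPr)2 (2.2 equiv), THF, −78 → −20 °C; MeI, −78 → 25 °C
Reagents that add atoms: iodomethane, CI
Why: Fráter–Seebach alkylation; the chelated dilithio alkoxide enolate is methylated anti to the alkoxide, giving the (2S,3R) isomer (about 9:1, purified), which is the C17 configuration.

Step 24
Reactants: 29 diethyl (2S,3R)-2-hydroxy-3-methylsuccinate
Product: 30 (2S,3R)-2-hydroxy-3-methylsuccinic acid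
Conditions: KOH, H2O/EtOH, 25 °C; then HCl (aq) to pH 1, continuous extraction
Reagents that add atoms: water (as aqueous KOH), O
Why: Saponification by acyl–oxygen cleavage; both stereocentres are untouched.

Step 25
Reactants: 30 (2S,3R)-2-hydroxy-3-methylsuccinic acid
Product: 31 (2S,5S)-2-tert-butyl-5-[(1R)-1-carboxyethyl]-1,3-dioxolan-4-one (fragment 2)
Conditions: tBuCHO, TsOH·H2O (cat.), H2SO4 (cat.), pentane, reflux, Dean–Stark
Reagents that add atoms: pivalaldehyde (2,2-dimethylpropanal), CC(C)(C)C=O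
Why: Acid-catalysed acetalisation of the α-hydroxy acid (Seebach self-regeneration of stereocentres); the cis dioxolanone is thermodynamically favoured and crystalline.

Step 26
Reactants: 27 C9 aldehyde (fragment 1); 31 dioxolanone acid (fragment 2)
Product: 32 aldol adduct (9R carbinol, 8R dioxolanone, C19 acid)
Conditions: 31 (1.5 equiv), LiN(SiMe3)2 (3.1 equiv), THF, −78 °C; then 27, −78 °C; AcOH quench at −78 °C
Reagents that add atoms: none
Why: Intermolecular aldol addition of the dioxolanone lithium enolate (carboxylate dianion): the aldehyde adds trans to the tert-butyl group, so C8 keeps the malate configuration (retention, 8R), and Felkin–Anh attack anti to the quaternary C1 substituent of the α-branched aldehyde gives 9R.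

Step 27
Reactants: 32 aldol adduct
Product: 34 C9 TES ether acid, via bis-triethylsilyl derivative 33 (not isolated)
Conditions: Et3SiOTf (2.5 equiv), 2,6-lutidine, CH2Cl2, −78 → −20 °C; then pH 7 buffer, THF, 0 °C
Reagents that add atoms: triethylsilyl trifluoromethanesulfonate, CC[Si](CC)(CC)OS(=O)(=O)C(F)(F)F
Why: Silylation of the hindered C9 carbinol by the silyl triflate; the C19 silyl ester hydrolyses on buffered work-up, and protection blocks lactonisation of C19 onto O9.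

Step 28
Reactants: 34 TES ether acid
Product: 35 dioxolanyl lactol (C7 hemiacetal)
Conditions: iBu2AlH (3 equiv), CH2Cl2, −78 °C
Reagents that add atoms: none
Why: Partial reduction of the activated dioxolanone carbonyl to the stable cyclic hemiacetal; the C19 acid sits as an unreactive aluminium carboxylate.

Step 29
Reactants: 35 lactol
Product: 36 C7 vinyl C8 tertiary alcohol C19 acid
Conditions: Ph3PCH3Br, KN(SiMe3)2 (excess ylide), THF, 0 → 25 °C
Reagents that add atoms: methyltriphenylphosphonium bromide, C[P+](c1ccccc1)(c1ccccc1)c1ccccc1.[Br-]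
Why: Wittig methylenation of the open-chain aldehyde of the lactol; the hemiacetal alkoxide expels pivalaldehyde and frees the C8 hydroxyl, and C6 is introduced.

Step 30
Reactants: 36 vinyl carbinol acid
Product: 37 iodolactone (γ-lactone C19–O–C7, C6 iodide)
Conditions: I2, NaHCO3, MeCN/H2O, 0 °C, dark
Reagents that add atoms: iodine, II
Why: Kinetic 5-exo iodolactonisation; with the allylic hydroxyl in the plane (Chamberlin model) the CH2I group ends cis to the C8 hydroxyl and trans to the bulky C9 chain, giving 7R.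

Step 31
Reactants: 37 iodolactone
Product: 38 lactone aldehyde (C6 aldehyde)
Conditions: AgBF4, Me2SO, 25 °C; then Et3N
Reagents that add atoms: dimethyl sulfoxide, CS(C)=O
Why: Kornblum oxidation; silver-assisted displacement of iodide by the sulfoxide oxygen and base-induced collapse of the alkoxysulfonium salt give the aldehyde.

Step 32
Reactants: 38 lactone aldehyde
Product: 39 macrocyclic C6 allylic alcohols (both C6 epimers, used as the mixture)
Conditions: CrCl2 (10 equiv), NiCl2 (0.2 equiv), Me2SO/THF, 25 °C, 0.002 M (slow addition)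
Reagents that add atoms: none
Why: Intramolecular Nozaki–Hiyama–Kishi coupling: nickel inserts into the alkenyl triflate, transmetalation gives the alkenylchromium, which adds to the aldehyde and closes the ten-membered ring at C5–C6; C6 is reset in steps 33–34.

Step 33
Reactants: 39 macrocyclic allylic alcohols
Product: 40 macrocyclic α-methylene ketone (C6 ketone)
Conditions: Dess–Martin periodinane, NaHCO3, CH2Cl2, 0 °C
Reagents that add atoms: none
Why: Dess–Martin oxidation converges both C6 epimers to one enone without base.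

Step 34
Reactants: 40 macrocyclic enone
Product: 41 macrocyclic 6R allylic alcohol (6-OH anti to 8-OH)
Conditions: Me4NBH(OAc)3, MeCN/AcOH, −30 °C
Reagents that add atoms: none
Why: Evans–Saksena hydroxyl-directed reduction; hydride is delivered intramolecularly from the C8 alkoxyborohydride through a chair with C5 and C9 equatorial, placing the new hydroxyl anti to the C8 oxygen (6R).

Step 35
Reactants: 41 6R allylic alcohol
Product: 42 6S chloride
Conditions: PPh3, Cl3CC(O)CCl3, 2,6-di-tert-butylpyridine, CH2Cl2, −20 → 0 °C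
Reagents that add atoms: hexachloroacetone, ClC(Cl)(Cl)C(=O)C(Cl)(Cl)Cl
Why: Appel-type chlorination (PPh3/hexachloroacetone); chloride displaces the alkoxyphosphonium ion by SN2 with inversion and without allylic transposition, giving 6S.

Step 36
Reactants: 42 chloride
Product: 43 C2,C12-diol (C9 OTES)
Conditions: DDQ, CH2Cl2/pH 7 buffer, 0 → 25 °C
Reagents that add atoms: none
Why: Oxidative cleavage of both 4-methoxybenzyl ethers (benzylic hydride abstraction, then hydrolysis); silyl ether, oxirane, lactone and allylic chloride are inert.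

Step 37
Reactants: 43 diol
Product: 44 C2,C12-diacetate C9 TES ether
Conditions: Ac2O, pyridine, 4-(dimethylamino)pyridine (cat.), CH2Cl2, 0 → 25 °C
Reagents that add atoms: acetic anhydride, CC(=O)OC(C)=O
Why: Acylation of the two secondary hydroxyls; the tertiary C8–OH is too hindered and C9 is still silylated.

Step 38
Reactants: 44 diacetate TES ether
Product: 45 target CNP0242711.1
Conditions: HF·pyridine, pyridine, THF, 0 °C
Reagents that add atoms: none
Why: Buffered fluoride desilylation releases the C9 hydroxyl while sparing acetates, oxirane, lactone and allylic chloride.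

**Compound list**

1 | 2-methylcyclopentane-1,3-dione | CC1C(=O)CCC1=O | starting material
2 | pent-1-en-3-one (ethyl vinyl ketone) | C=CC(=O)CC | starting material
3 | 2-methyl-2-(3-oxopentyl)cyclopentane-1,3-dione | CCC(=O)CCC1(C)C(=O)CCC1=O | intermediate
4 | (S)-4,7a-dimethyl-2,3,7,7a-tetrahydro-1H-indene-1,5(6H)-dione | C1C(=O)[C@]2(C)C(=C(C)C(=O)CC2)C1 | intermediate
5 | (1S,7aS)-1-hydroxy-4,7a-dimethyl-1,2,3,6,7,7a-hexahydro-5H-inden-5-one (2β-OH) | C1[C@H](O)[C@]2(C)C(=C(C)C(=O)CC2)C1 | intermediate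
6 | 2β-TBS ether of 5 | C1[C@H](O[Si](C)(C)C(C)(C)C)[C@]2(C)C(=C(C)C(=O)CC2)C1 | intermediate
7 | C12 trimethylsilyl dienol ether of 6 (not isolated) | C1[C@H](O[Si](C)(C)C(C)(C)C)[C@]2(C)C(=C(C)C(O[Si](C)(C)C)=CC2)C1 | intermediate
8 | cross-conjugated dienone (C12 ketone, C10=C11, C13=C14, 2β-OTBS) | C1[C@H](O[Si](C)(C)C(C)(C)C)[C@]2(C)C(=C(C)C(=O)C=C2)C1 | intermediate
9 | 13α,14α-epoxy enone | C1[C@H](O[Si](C)(C)C(C)(C)C)[C@]2(C)C(=C(C)C(=O)[C@@H]3O[C@@H]32)C1 | intermediate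
10 | 13α,14α-epoxy-12α-allylic alcohol | C1[C@H](O[Si](C)(C)C(C)(C)C)[C@]2(C)C(=C(C)[C@H](O)[C@@H]3O[C@@H]32)C1 | intermediate
11 | trans-hydrindane epoxy alcohol (10α-H, 11β-CH3, 12α-OH, 2β-OTBS) | C1[C@H](O[Si](C)(C)C(C)(C)C)[C@]2(C)[C@H]([C@@H](C)[C@H](O)[C@@H]3O[C@@H]32)C1 | intermediate
12 | 12α-PMB ether of 11 | C1[C@H](O[Si](C)(C)C(C)(C)C)[C@]2(C)[C@H]([C@@H](C)[C@H](OCc4ccc(OC)cc4)[C@@H]3O[C@@H]32)C1 | intermediate
13 | 2β-alcohol (12α-OPMB) | C1[C@H](O)[C@]2(C)[C@H]([C@@H](C)[C@H](OCc4ccc(OC)cc4)[C@@H]3O[C@@H]32)C1 | intermediate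
14 | C2 ketone (trans-hydrindanone) | C1C(=O)[C@]2(C)[C@H]([C@@H](C)[C@H](OCc4ccc(OC)cc4)[C@@H]3O[C@@H]32)C1 | intermediate
15 | C2 trimethylsilyl enol ether (not isolated) | C1=C(O[Si](C)(C)C)[C@]2(C)[C@H]([C@@H](C)[C@H](OCc4ccc(OC)cc4)[C@@H]3O[C@@H]32)C1 | intermediate
16 | cyclopentenone (C2 ketone, C3=C9) | C=1C(=O)[C@]2(C)[C@H]([C@@H](C)[C@H](OCc4ccc(OC)cc4)[C@@H]3O[C@@H]32)C=1 | intermediate
17 | 2β-allylic alcohol | C=1[C@H](O)[C@]2(C)[C@H]([C@@H](C)[C@H](OCc4ccc(OC)cc4)[C@@H]3O[C@@H]32)C=1 | intermediate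
18 | 2α-(4-nitrobenzoate) | C=1[C@@H](OC(=O)c5ccc(cc5)[N+](=O)[O-])[C@]2(C)[C@H]([C@@H](C)[C@H](OCc4ccc(OC)cc4)[C@@H]3O[C@@H]32)C=1 | intermediate
19 | 2α-allylic alcohol | C=1[C@@H](O)[C@]2(C)[C@H]([C@@H](C)[C@H](OCc4ccc(OC)cc4)[C@@H]3O[C@@H]32)C=1 | intermediate
20 | 2α,12α-bis-PMB ether cyclopentene | C=1[C@@H](OCc5ccc(OC)cc5)[C@]2(C)[C@H]([C@@H](C)[C@H](OCc4ccc(OC)cc4)[C@@H]3O[C@@H]32)C=1 | intermediate
21 | C3 aldehyde C9 methoxy hydroperoxide (not isolated) | O=C[C@@H](OCc5ccc(OC)cc5)[C@]2(C)[C@H]([C@@H](C)[C@H](OCc4ccc(OC)cc4)[C@@H]3O[C@@H]32)C(OC)OO | intermediate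
22 | C3 aldehyde C9 methyl ester | O=C[C@@H](OCc5ccc(OC)cc5)[C@]2(C)[C@H]([C@@H](C)[C@H](OCc4ccc(OC)cc4)[C@@H]3O[C@@H]32)C(=O)OC | intermediate
23 | (E)-enone (C3=C4, C5 ketone) | CC(=O)/C=C/[C@@H](OCc5ccc(OC)cc5)[C@]2(C)[C@H]([C@@H](C)[C@H](OCc4ccc(OC)cc4)[C@@H]3O[C@@H]32)C(=O)OC | intermediate
24 | C5 methyl ketone | CC(=O)CC[C@@H](OCc5ccc(OC)cc5)[C@]2(C)[C@H]([C@@H](C)[C@H](OCc4ccc(OC)cc4)[C@@H]3O[C@@H]32)C(=O)OC | intermediate
25 | C5 alkenyl triflate C9 methyl ester | C=C(OS(=O)(=O)C(F)(F)F)CC[C@@H](OCc5ccc(OC)cc5)[C@]2(C)[C@H]([C@@H](C)[C@H](OCc4ccc(OC)cc4)[C@@H]3O[C@@H]32)C(=O)OC | intermediate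
26 | C9 primary alcohol | C=C(OS(=O)(=O)C(F)(F)F)CC[C@@H](OCc5ccc(OC)cc5)[C@]2(C)[C@H]([C@@H](C)[C@H](OCc4ccc(OC)cc4)[C@@H]3O[C@@H]32)CO | intermediate
27 | C9 aldehyde (fragment 1) | C=C(OS(=O)(=O)C(F)(F)F)CC[C@@H](OCc5ccc(OC)cc5)[C@]2(C)[C@H]([C@@H](C)[C@H](OCc4ccc(OC)cc4)[C@@H]3O[C@@H]32)C=O | intermediate
28 | diethyl (S)-malate | CCOC(=O)C[C@H](O)C(=O)OCC | starting material
29 | diethyl (2S,3R)-2-hydroxy-3-methylsuccinate | CCOC(=O)[C@@H](O)[C@@H](C)C(=O)OCC | intermediate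
30 | (2S,3R)-2-hydroxy-3-methylsuccinic acid | OC(=O)[C@@H](O)[C@@H](C)C(=O)O | intermediate
31 | (2S,5S)-2-tert-butyl-5-[(1R)-1-carboxyethyl]-1,3-dioxolan-4-one (fragment 2) | O=C1O[C@@H](C(C)(C)C)O[C@H]1[C@@H](C)C(=O)O | intermediate
32 | aldol adduct (9R-OH, 8R dioxolanone, C19 acid) | C=C(OS(=O)(=O)C(F)(F)F)CC[C@@H](OCc5ccc(OC)cc5)[C@]2(C)[C@H]([C@@H](C)[C@H](OCc4ccc(OC)cc4)[C@@H]3O[C@@H]32)[C@@H](O)[C@]6(O[C@H](C(C)(C)C)OC6=O)[C@@H](C)C(=O)O | intermediate
33 | C9 TES ether C19 TES ester (not isolated) | C=C(OS(=O)(=O)C(F)(F)F)CC[C@@H](OCc5ccc(OC)cc5)[C@]2(C)[C@H]([C@@H](C)[C@H](OCc4ccc(OC)cc4)[C@@H]3O[C@@H]32)[C@@H](O[Si](CC)(CC)CC)[C@]6(O[C@H](C(C)(C)C)OC6=O)[C@@H](C)C(=O)O[Si](CC)(CC)CC | intermediate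
34 | C9 TES ether acid | C=C(OS(=O)(=O)C(F)(F)F)CC[C@@H](OCc5ccc(OC)cc5)[C@]2(C)[C@H]([C@@H](C)[C@H](OCc4ccc(OC)cc4)[C@@H]3O[C@@H]32)[C@@H](O[Si](CC)(CC)CC)[C@]6(O[C@H](C(C)(C)C)OC6=O)[C@@H](C)C(=O)O | intermediate
35 | dioxolanyl lactol (C7 hemiacetal, epimers) | C=C(OS(=O)(=O)C(F)(F)F)CC[C@@H](OCc5ccc(OC)cc5)[C@]2(C)[C@H]([C@@H](C)[C@H](OCc4ccc(OC)cc4)[C@@H]3O[C@@H]32)[C@@H](O[Si](CC)(CC)CC)[C@]6(O[C@H](C(C)(C)C)OC6O)[C@@H](C)C(=O)O | intermediate
36 | C7 vinyl C8 tertiary alcohol C19 acid | C=C(OS(=O)(=O)C(F)(F)F)CC[C@@H](OCc5ccc(OC)cc5)[C@]2(C)[C@H]([C@@H](C)[C@H](OCc4ccc(OC)cc4)[C@@H]3O[C@@H]32)[C@@H](O[Si](CC)(CC)CC)[C@](C=C)(O)[C@@H](C)C(=O)O | intermediate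
37 | iodolactone (C6 iodide) | C=C(OS(=O)(=O)C(F)(F)F)CC[C@@H](OCc5ccc(OC)cc5)[C@]2(C)[C@H]([C@@H](C)[C@H](OCc4ccc(OC)cc4)[C@@H]3O[C@@H]32)[C@@H](O[Si](CC)(CC)CC)[C@]6(O)[C@@H](C)C(=O)O[C@H]6CI | intermediate
38 | lactone aldehyde (C6 aldehyde) | C=C(OS(=O)(=O)C(F)(F)F)CC[C@@H](OCc5ccc(OC)cc5)[C@]2(C)[C@H]([C@@H](C)[C@H](OCc4ccc(OC)cc4)[C@@H]3O[C@@H]32)[C@@H](O[Si](CC)(CC)CC)[C@]6(O)[C@@H](C)C(=O)O[C@H]6C=O | intermediate
39 | macrocyclic C6 allylic alcohols (C6 epimers) | C=C1CC[C@@H](OCc5ccc(OC)cc5)[C@]2(C)[C@H]([C@@H](C)[C@H](OCc4ccc(OC)cc4)[C@@H]3O[C@@H]32)[C@@H](O[Si](CC)(CC)CC)[C@]6(O)[C@@H](C)C(=O)O[C@H]6C1O | intermediate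
40 | macrocyclic α-methylene ketone (C6 ketone) | C=C1CC[C@@H](OCc5ccc(OC)cc5)[C@]2(C)[C@H]([C@@H](C)[C@H](OCc4ccc(OC)cc4)[C@@H]3O[C@@H]32)[C@@H](O[Si](CC)(CC)CC)[C@]6(O)[C@@H](C)C(=O)O[C@H]6C1=O | intermediate
41 | macrocyclic 6R allylic alcohol | C=C1CC[C@@H](OCc5ccc(OC)cc5)[C@]2(C)[C@H]([C@@H](C)[C@H](OCc4ccc(OC)cc4)[C@@H]3O[C@@H]32)[C@@H](O[Si](CC)(CC)CC)[C@]6(O)[C@@H](C)C(=O)O[C@H]6[C@@H]1O | intermediate
42 | 6S chloride (bis-PMB, C9 OTES) | C=C1CC[C@@H](OCc5ccc(OC)cc5)[C@]2(C)[C@H]([C@@H](C)[C@H](OCc4ccc(OC)cc4)[C@@H]3O[C@@H]32)[C@@H](O[Si](CC)(CC)CC)[C@]6(O)[C@@H](C)C(=O)O[C@H]6[C@H]1Cl | intermediate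
43 | C2,C12-diol (C9 OTES) | C=C1CC[C@@H](O)[C@]2(C)[C@H]([C@@H](C)[C@H](O)[C@@H]3O[C@@H]32)[C@@H](O[Si](CC)(CC)CC)[C@]6(O)[C@@H](C)C(=O)O[C@H]6[C@H]1Cl | intermediate
44 | C2,C12-diacetate C9 TES ether | C=C1CC[C@@H](OC(C)=O)[C@]2(C)[C@H]([C@@H](C)[C@H](OC(C)=O)[C@@H]3O[C@@H]32)[C@@H](O[Si](CC)(CC)CC)[C@]6(O)[C@@H](C)C(=O)O[C@H]6[C@H]1Cl | intermediate
45 | CNP0242711.1 | C=C1CC[C@@H](OC(C)=O)[C@]2(C)[C@H]([C@@H](C)[C@H](OC(C)=O)[C@@H]3O[C@@H]32)[C@@H](O)[C@]2(O)[C@@H](C)C(=O)O[C@H]2[C@H]1Cl | target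

**Count and risks**

Total step count: 38. Longest linear sequence: 35 steps (steps 1–22, then 26–38); the second branch (steps 23–25) is 3 steps.

Most likely to fail, first: step 26. The fully substituted dioxolanone enolate may add to the hindered aldehyde slowly or give the wrong C9 epimer if its intrinsic facial preference opposes Felkin control. The fallback builds the same bond by acylation and sets C9 separately by hydride. It sets out from 27: chlorite oxidation (NaClO2, NaH2PO4, 2-methylbut-2-ene) gives the C9 carboxylic acid F1; cyanuric fluoride and pyridine give the acyl fluoride F2; Claisen-type C-acylation of the dilithio derivative of 31 (LiN(SiMe3)2, THF, −78 °C), again trans to the tert-butyl group, gives the C9 keto dioxolanone F3; reduction of that ketone with Zn(BH4)2 in Et2O at −20 °C (or NaBH4/CeCl3·7H2O if the chelate gives the other epimer) returns to 32.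

Second: step 32. Ten-membered ring closure can lose to oligomerisation or triflate reduction. The fallback closes the same C5–C6 bond by a palladium-catalysed acyl coupling and lands directly on the enone. It sets out from 38: NaClO2 oxidation gives the C6 carboxylic acid F4; ethanethiol, a carbodiimide and 4-(dimethylamino)pyridine give the S-ethyl thioester F5; Pd(PPh3)4, Me3SnSnMe3 and LiCl convert the alkenyl triflate into the alkenylstannane F6; intramolecular Liebeskind–Srogl coupling (Pd2(dba)3, P(2-furyl)3, Cu(O2CC4H3S), THF, high dilution) returns to 40, bypassing 39.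

Third: step 35. The hindered allylic carbinol may react by SN2′ to give the rearranged primary C16 chloride, or ionise. The fallback masks the methylene so that C6 is not allylic during chlorination. It sets out from 40: conjugate addition of benzeneselenol (PhSeSePh, NaBH4, EtOH, 0 °C) gives the β-(phenylselanyl)methyl ketone F7; the same directed reduction (Me4NBH(OAc)3) gives the 6R alcohol F8; chlorination with inversion (PPh3, Cl3CC(O)CCl3, or 1-chloro-N,N,2-trimethylprop-1-en-1-amine) gives the 6S chloride F9; oxidation with H2O2 and pyridine in CH2Cl2 at 0 °C triggers selenoxide syn-elimination toward C5–H (the only β-hydrogen) and returns to 42.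

**Further compounds**

F1 | step 26 | C9 carboxylic acid of fragment 1 | C=C(OS(=O)(=O)C(F)(F)F)CC[C@@H](OCc5ccc(OC)cc5)[C@]2(C)[C@H]([C@@H](C)[C@H](OCc4ccc(OC)cc4)[C@@H]3O[C@@H]32)C(=O)O
F2 | step 26 | C9 acyl fluoride | C=C(OS(=O)(=O)C(F)(F)F)CC[C@@H](OCc5ccc(OC)cc5)[C@]2(C)[C@H]([C@@H](C)[C@H](OCc4ccc(OC)cc4)[C@@H]3O[C@@H]32)C(F)=O
F3 | step 26 | C9 keto dioxolanone acid | C=C(OS(=O)(=O)C(F)(F)F)CC[C@@H](OCc5ccc(OC)cc5)[C@]2(C)[C@H]([C@@H](C)[C@H](OCc4ccc(OC)cc4)[C@@H]3O[C@@H]32)C(=O)[C@]6(O[C@H](C(C)(C)C)OC6=O)[C@@H](C)C(=O)O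
F4 | step 32 | lactone C6 carboxylic acid | C=C(OS(=O)(=O)C(F)(F)F)CC[C@@H](OCc5ccc(OC)cc5)[C@]2(C)[C@H]([C@@H](C)[C@H](OCc4ccc(OC)cc4)[C@@H]3O[C@@H]32)[C@@H](O[Si](CC)(CC)CC)[C@]6(O)[C@@H](C)C(=O)O[C@H]6C(=O)O
F5 | step 32 | lactone C6 S-ethyl thioester | C=C(OS(=O)(=O)C(F)(F)F)CC[C@@H](OCc5ccc(OC)cc5)[C@]2(C)[C@H]([C@@H](C)[C@H](OCc4ccc(OC)cc4)[C@@H]3O[C@@H]32)[C@@H](O[Si](CC)(CC)CC)[C@]6(O)[C@@H](C)C(=O)O[C@H]6C(=O)SCC
F6 | step 32 | alkenylstannane S-ethyl thioester | C=C([Sn](C)(C)C)CC[C@@H](OCc5ccc(OC)cc5)[C@]2(C)[C@H]([C@@H](C)[C@H](OCc4ccc(OC)cc4)[C@@H]3O[C@@H]32)[C@@H](O[Si](CC)(CC)CC)[C@]6(O)[C@@H](C)C(=O)O[C@H]6C(=O)SCC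
F7 | step 35 | macrocyclic C16 phenylselanyl ketone (C5 epimers) | c7ccccc7[Se]CC1CC[C@@H](OCc5ccc(OC)cc5)[C@]2(C)[C@H]([C@@H](C)[C@H](OCc4ccc(OC)cc4)[C@@H]3O[C@@H]32)[C@@H](O[Si](CC)(CC)CC)[C@]6(O)[C@@H](C)C(=O)O[C@H]6C1=O
F8 | step 35 | C16 phenylselanyl 6R alcohol | c7ccccc7[Se]CC1CC[C@@H](OCc5ccc(OC)cc5)[C@]2(C)[C@H]([C@@H](C)[C@H](OCc4ccc(OC)cc4)[C@@H]3O[C@@H]32)[C@@H](O[Si](CC)(CC)CC)[C@]6(O)[C@@H](C)C(=O)O[C@H]6[C@@H]1O
F9 | step 35 | C16 phenylselanyl 6S chloride | c7ccccc7[Se]CC1CC[C@@H](OCc5ccc(OC)cc5)[C@]2(C)[C@H]([C@@H](C)[C@H](OCc4ccc(OC)cc4)[C@@H]3O[C@@H]32)[C@@H](O[Si](CC)(CC)CC)[C@]6(O)[C@@H](C)C(=O)O[C@H]6[C@H]1Cl
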